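**Retrosynthetic overview**
1. Feature: the tertiary carbinol carbon and the adjacent ring-fusion CH, both shared by the five-membered indane ring and the 4-hydroxycyclopent-2-enone ring, lie β and α to the cyclopentenone C=O (an aldol retron). Cutting the CH–C(OH) bond opens both five-membered rings to one achiral naphtho-fused (Z)-cyclooct-2-ene-1,4-dione.
2. After the aldol, the phenalenone enone ring is closed between C5 (acyl group, from an iodide placed ortho to OMe) and the peri carbon C4 by ynone hydroarylation; O-demethylation is last.
3. The eight-membered ring comes from ring-closing metathesis of two vinyl carbinols followed by double oxidation; both arms derive from a naphthalene 1,2-diester-level intermediate.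
4. The naphthodioxine ketal is made by double oxa-Michael addition of 1,8-dihydroxynaphthalene to a 1-naphthylpropiolate, itself built from 6-methoxy-2-naphthol (C1 formylation, C2 triflate carbonylation, C5 iodination).
5. Ring order: dioxine ketal ring → eight-membered ring → indane and cyclopentenone rings together → phenalenone ring.

Key step: step 13

Locants: C1–C8 of the central naphthalene keep the numbering of 6-methoxy-2-naphthol throughout (C1 ketal arm, C2 acyl arm, C5 iodine, C6 OMe).
Assumption: the sense of induction in step 13 is assigned from the acid-directed anti-enamine model of proline aldolisations; if the mirror-image series forms, (2R,4S)-4-fluoroproline is used with nothing else changed.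

**Step 1**
Reactants: 1 6-methoxy-2-naphthol
Product: 2 2-hydroxy-6-methoxy-1-naphthaldehyde
Conditions: MgCl2, Et3N, (CH2O)n, MeCN, reflux; aq. HCl
Reagents that add atoms: paraformaldehyde (as formaldehyde), C=O
Why: Magnesium-phenoxide-directed ortho-formylation (Casnati–Skattebøl) delivers formaldehyde only ortho to the hydroxyl, and of the two ortho carbons the α-position C1 is by far the more nucleophilic.

**Step 2**
Reactants: 2 2-hydroxy-6-methoxy-1-naphthaldehyde
Product: 3 1-formyl-6-methoxynaphthalen-2-yl trifluoromethanesulfonate
Conditions: Tf2O, pyridine, CH2Cl2, 0 °C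
Reagents that add atoms: trifluoromethanesulfonic anhydride, O=S(=O)(OS(=O)(=O)C(F)(F)F)C(F)(F)F
Why: O-Sulfonylation of the phenol turns the C2 oxygen into a leaving group for palladium chemistry, and the aldehyde is inert to the anhydride.

**Step 3**
Reactants: 3 1-formyl-6-methoxynaphthalen-2-yl trifluoromethanesulfonate
Product: 4 methyl 1-formyl-6-methoxy-2-naphthoate
Conditions: Pd(OAc)2 (5 mol%), dppp, CO (1 atm), Et3N, MeOH/DMF, 70 °C
Reagents that add atoms: carbon monoxide, [C-]#[O+]; methanol, CO
Why: Palladium-catalysed alkoxycarbonylation of an aryl triflate (oxidative addition into C2–OTf, CO insertion, methanolysis) installs the carbon that becomes the aryl ketone and leaves the ortho aldehyde untouched.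

**Step 4**
Reactants: 4 methyl 1-formyl-6-methoxy-2-naphthoate
Product: 5 methyl 1-formyl-5-iodo-6-methoxy-2-naphthoate
Conditions: NIS, TFA (cat.), MeCN, rt, dark
Reagents that add atoms: N-iodosuccinimide, O=C1CCC(=O)N1I
Why: Electrophilic aromatic iodination goes to the α-carbon ortho to OMe (C5) of the only activated ring, as in 2-methoxynaphthalene, and this iodide is carried as a spectator so that the later acyl group is placed by cross-coupling instead of by a Friedel–Crafts acylation that the more electron-rich dioxynaphthalene would intercept.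

**Step 5**
Reactants: 5 methyl 1-formyl-5-iodo-6-methoxy-2-naphthoate
Product: 6 methyl 1-ethynyl-5-iodo-6-methoxy-2-naphthoate
Conditions: dimethyl (1-diazo-2-oxopropyl)phosphonate, K2CO3, MeOH, 0 °C to rt
Reagents that add atoms: Bestmann–Ohira reagent, COP(=O)(OC)C(=[N+]=[N-])C(C)=O
Why: Seyferth–Gilbert homologation in the Ohira–Bestmann form converts the aryl aldehyde into the terminal alkyne under mild carbonate conditions in which methyl ester and aryl iodide are unchanged.

**Step 6**
Reactants: 6 methyl 1-ethynyl-5-iodo-6-methoxy-2-naphthoate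
Product: 8 methyl 5-iodo-6-methoxy-1-(3-methoxy-3-oxoprop-1-yn-1-yl)-2-naphthoate, via lithium acetylide 7 (not isolated)
Conditions: LiHMDS, THF, −78 °C; then ClCO2Me, −78 to 0 °C
Reagents that add atoms: methyl chloroformate, COC(=O)Cl
Why: Deprotonation of the terminal alkyne and C-acylation of the acetylide give the alkynoate, the silylamide base being non-nucleophilic towards the ester and not exchanging the aryl iodide.

**Step 7**
Reactants: 8 methyl 5-iodo-6-methoxy-1-(3-methoxy-3-oxoprop-1-yn-1-yl)-2-naphthoate; 9 1,8-dihydroxynaphthalene
Product: 11 methyl 5-iodo-6-methoxy-1-[2-(2-methoxy-2-oxoethyl)naphtho[1,8-de][1,3]dioxin-2-yl]-2-naphthoate, via aryloxyacrylate mono-adduct 10 (not isolated)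
Conditions: Cs2CO3 (0.3 equiv), DMF (degassed), rt to 50 °C
Reagents that add atoms: 1,8-dihydroxynaphthalene (compound 9), Oc1cccc2cccc(O)c12
Why: Double oxa-Michael addition of a bis-phenol to an alkynoate, in which the first phenoxide adds to the aryl-bearing β-carbon and the peri hydroxyl then closes the six-membered dioxine 6-exo-trig onto the β-aryloxyacrylate, builds the ketal at a linear sp carbon instead of by condensation at a doubly ortho-flanked aryl ketone.

**Step 8**
Reactants: 11 methyl 5-iodo-6-methoxy-1-[2-(2-methoxy-2-oxoethyl)naphtho[1,8-de][1,3]dioxin-2-yl]-2-naphthoate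
Product: 12 2-[2-[2-(hydroxymethyl)-5-iodo-6-methoxynaphthalen-1-yl]naphtho[1,8-de][1,3]dioxin-2-yl]ethan-1-ol
Conditions: DIBAL-H, CH2Cl2, −78 to 0 °C; Rochelle salt
Reagents that add atoms: none
Why: Hydride reduction of both esters to the primary alcohols spares the aryl iodide and the aryl ketal and avoids an unreliable partial reduction of the aryl ester.

**Step 9**
Reactants: 12 2-[2-[2-(hydroxymethyl)-5-iodo-6-methoxynaphthalen-1-yl]naphtho[1,8-de][1,3]dioxin-2-yl]ethan-1-ol
Product: 13 5-iodo-6-methoxy-1-[2-(2-oxoethyl)naphtho[1,8-de][1,3]dioxin-2-yl]-2-naphthaldehyde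
Conditions: Dess–Martin periodinane, CH2Cl2, 0 °C to rt
Reagents that add atoms: none
Why: Dess–Martin oxidation of both primary alcohols works without amine base, which protects the β,β-bis(aryloxy) aldehyde from E1cB loss of a ketal oxygen.

**Step 10**
Reactants: 13 5-iodo-6-methoxy-1-[2-(2-oxoethyl)naphtho[1,8-de][1,3]dioxin-2-yl]-2-naphthaldehyde; 14 vinylmagnesium bromide
Product: 15 1-[1-[2-(2-hydroxybut-3-en-1-yl)naphtho[1,8-de][1,3]dioxin-2-yl]-5-iodo-6-methoxynaphthalen-2-yl]prop-2-en-1-ol (diastereomer mixture)
Conditions: vinylMgBr, THF, −78 °C; aq. NH4Cl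
Reagents that add atoms: vinylmagnesium bromide (compound 14), C=C[Mg]Br
Why: Twofold Grignard 1,2-addition at low temperature outruns enolisation of the β-aryloxy aldehyde and does not exchange the aryl iodide, and the two carbinol centres that form without control are erased by oxidation in step 12.

**Step 11**
Reactants: 15 1-[1-[2-(2-hydroxybut-3-en-1-yl)naphtho[1,8-de][1,3]dioxin-2-yl]-5-iodo-6-methoxynaphthalen-2-yl]prop-2-en-1-ol
Product: 16 cyclooctenediol (5-iodo-6-methoxynaphtho-fused (Z)-cyclooct-2-ene-1,4-diol spiro-naphthodioxine ketal; diastereomer mixture)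
Conditions: Grubbs II (5–10 mol%), CH2Cl2 (2 mM), 40 °C
Reagents that add atoms: none
Why: Ring-closing metathesis of a diene held together by the ortho-disubstituted arene and the fully substituted ketal carbon favours the eight-membered ring, the ring size enforces the Z-alkene, and free allylic alcohols are tolerated by the ruthenium carbene.

**Step 12**
Reactants: 16 cyclooctenediol
Product: 17 enedione (5-iodo-6-methoxynaphtho-fused (Z)-cyclooct-2-ene-1,4-dione spiro-naphthodioxine ketal)
Conditions: Dess–Martin periodinane, CH2Cl2, 0 °C; used at once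
Reagents that add atoms: none
Why: Dess–Martin oxidation of the allylic and the benzylic-allylic alcohol gives the (Z)-ene-1,4-dione directly under amine-free conditions, so that neither conjugate addition nor a premature racemic aldol closure is triggered.

**Step 13**
Reactants: 17 enedione
Product: 19 aldol (cis-fused hydroxycyclopentenone-indane spiroketal with S-methine and R-carbinol; 5-iodo-6-methoxy series), via dienamine 18 (not isolated)
Conditions: (2S,4R)-4-fluoroproline (20 mol%), DMSO, rt
Reagents that add atoms: none
Why: The secondary amine condenses with the only enolisable carbonyl, the enone ketone next to the ring CH2, to give the cross-conjugated dienamine 18, whose nucleophilic carbon faces the aryl ketone carbon across the tub-shaped eight-membered ring (1,5-relationship); C–C bond formation with proton transfer from the catalyst's carboxylic acid to the ketone oxygen and hydrolysis of the iminium ion then release 19 and the catalyst. The closest known reaction type is the proline-type amine-catalysed enantioselective transannular aldolisation of cyclooctane-1,4-diones to cis-bicyclo[3.3.0]octane β-hydroxy ketones, and the ring closure itself is the familiar aldol cyclisation of (Z)-ene-1,4-diones to 4-hydroxycyclopent-2-enones. The indane ring closes 5-(enolexo)-exo-trig and the cyclopentenone ring 5-(enolendo)-exo-trig, the second mode being imposed and made feasible by the transannular proximity of the two carbons. The methine centre is set by the enamine face that is attacked, namely the face that carries the carboxylic acid of the (2S)-pyrrolidine in the anti-enamine, acid-directed transition state, which should make it (S); the carbinol centre follows as (R) because two five-membered rings can only be cis-fused. Only enantioface selectivity is required, since regioselectivity is fixed by the substrate (one enolisable position, one carbonyl within reach) and dehydration of the aldol is impossible (it would give a cyclopentadienone); the amine-catalysed path must outrun the uncatalysed racemic closure and β-elimination of a ketal aryloxide from the enamine, which is why a zwitterionic catalyst without added base is used at room temperature.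

**Step 14**
Reactants: 19 aldol; 20 (trimethylsilyl)acetylene
Product: 21 silyl ynone (19 with C5–I replaced by C5–C(=O)–C≡C–SiMe3)
Conditions: PdCl2(PPh3)2 (5 mol%), CuI (5 mol%), CO (1 atm), Et3N, THF, rt
Reagents that add atoms: carbon monoxide, [C-]#[O+]; (trimethylsilyl)acetylene (compound 20), C#C[Si](C)(C)C
Why: Carbonylative Sonogashira coupling (oxidative addition into C5–I, CO insertion to the aroylpalladium species, coupling with the copper acetylide) places the propynoyl unit exactly at the iodinated carbon at room temperature, under conditions too weakly basic to open the tertiary aldol.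

**Step 15**
Reactants: 21 silyl ynone
Product: 22 ynone (C5–C(=O)–C≡CH)
Conditions: TBAF, AcOH (1:1), THF, −20 to 0 °C
Reagents that add atoms: none
Why: Protodesilylation with acetic-acid-buffered fluoride cleaves the activated C(sp)–Si bond without free base that could add to the ynone or provoke retro-aldol racemisation.

**Step 16**
Reactants: 22 ynone
Product: 23 spiropreussione B O-methyl ether
Conditions: [(JohnPhos)Au(MeCN)]SbF6 (5 mol%), ClCH2CH2Cl, rt to 50 °C
Reagents that add atoms: none
Why: Gold(I)-catalysed intramolecular hydroarylation (Friedel–Crafts-type alkenylation) of the aryl ynone has the π-activated terminal alkyne carbon attacked 6-endo-dig by the peri carbon C4, which is conjugatively activated by the C6 methoxy group and para to the alkyl-substituted C1, and rearomatisation with protodeauration gives the 9-methoxyphenalenone, attack by the methoxy oxygen being reversible with a non-nucleophilic counter-ion.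

**Step 17**
Reactants: 23 spiropreussione B O-methyl ether
Product: 24 spiropreussione B
Conditions: MgI2·OEt2 (3 equiv), toluene/THF, 40 °C; aq. NH4Cl
Reagents that add atoms: none
Why: Chelation-assisted O-demethylation of the methoxy group peri to the phenalenone carbonyl (a vinylogous methyl ester) has magnesium bridging the two oxygens while iodide removes the methyl group, leaving the aryl ketal, the enone and the tertiary alcohol, whose ionisation would give a cyclopentadienone-type cation, untouched.

**Compound list**
1 | 6-methoxy-2-naphthol | COc1ccc2cc(O)ccc2c1 | starting material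
2 | 2-hydroxy-6-methoxy-1-naphthaldehyde | COc1ccc2c(C=O)c(O)ccc2c1 | intermediate
3 | 1-formyl-6-methoxynaphthalen-2-yl trifluoromethanesulfonate | COc1ccc2c(C=O)c(OS(=O)(=O)C(F)(F)F)ccc2c1 | intermediate
4 | methyl 1-formyl-6-methoxy-2-naphthoate | COc1ccc2c(C=O)c(C(=O)OC)ccc2c1 | intermediate
5 | methyl 1-formyl-5-iodo-6-methoxy-2-naphthoate | COc1ccc2c(C=O)c(C(=O)OC)ccc2c1I | intermediate
6 | methyl 1-ethynyl-5-iodo-6-methoxy-2-naphthoate | COc1ccc2c(C#C)c(C(=O)OC)ccc2c1I | intermediate
7 | lithium acetylide of 6 (lithium [5-iodo-6-methoxy-2-(methoxycarbonyl)naphthalen-1-yl]ethynide) | COc1ccc2c(C#C[Li])c(C(=O)OC)ccc2c1I | intermediate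
8 | methyl 5-iodo-6-methoxy-1-(3-methoxy-3-oxoprop-1-yn-1-yl)-2-naphthoate | COc1ccc2c(C#CC(=O)OC)c(C(=O)OC)ccc2c1I | intermediate
9 | 1,8-dihydroxynaphthalene | Oc1cccc2cccc(O)c12 | starting material
10 | methyl 3-[(8-hydroxynaphthalen-1-yl)oxy]-3-[5-iodo-6-methoxy-2-(methoxycarbonyl)naphthalen-1-yl]prop-2-enoate (alkene geometry not defined) | COc1ccc2c(C(Oc3cccc4cccc(O)c34)=CC(=O)OC)c(C(=O)OC)ccc2c1I | intermediate
11 | methyl 5-iodo-6-methoxy-1-[2-(2-methoxy-2-oxoethyl)naphtho[1,8-de][1,3]dioxin-2-yl]-2-naphthoate | COc1ccc2c(C3(CC(=O)OC)Oc4cccc5cccc(O3)c45)c(C(=O)OC)ccc2c1I | intermediate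
12 | 2-[2-[2-(hydroxymethyl)-5-iodo-6-methoxynaphthalen-1-yl]naphtho[1,8-de][1,3]dioxin-2-yl]ethan-1-ol | COc1ccc2c(C3(CCO)Oc4cccc5cccc(O3)c45)c(CO)ccc2c1I | intermediate
13 | 5-iodo-6-methoxy-1-[2-(2-oxoethyl)naphtho[1,8-de][1,3]dioxin-2-yl]-2-naphthaldehyde | COc1ccc2c(C3(CC=O)Oc4cccc5cccc(O3)c45)c(C=O)ccc2c1I | intermediate
14 | vinylmagnesium bromide | C=C[Mg]Br | starting material
15 | 1-[1-[2-(2-hydroxybut-3-en-1-yl)naphtho[1,8-de][1,3]dioxin-2-yl]-5-iodo-6-methoxynaphthalen-2-yl]prop-2-en-1-ol; both carbinol centres unassigned, diastereomer mixture | COc1ccc2c(C3(CC(O)C=C)Oc4cccc5cccc(O3)c45)c(C(O)C=C)ccc2c1I | intermediate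
16 | cyclooctenediol: eight-membered ring fused to the naphthalene C1–C2 bond, ring sequence C1(naph)–spiro ketal carbon (C2 of the naphtho[1,8-de][1,3]dioxine)–CH2–CH(OH)–CH=CH (Z)–CH(OH)–C2(naph); I at C5, OMe at C6; carbinol centres unassigned, diastereomer mixture | COc1ccc2c(c1I)ccc3c2C1(Oc2cccc4cccc(c24)O1)CC(O)/C=C\C3O | intermediate
17 | enedione: as 16 with both carbinols oxidised, ring sequence C1(naph)–spiro ketal carbon–CH2–C(=O)–CH=CH (Z)–C(=O)–C2(naph); achiral | COc1ccc2c(c1I)ccc3c2C1(Oc2cccc4cccc(c24)O1)CC(=O)/C=C\C3=O | intermediate
18 | dienamine of 17 with (2S,4R)-4-fluoroproline: nitrogen on the former CH2-flanked carbonyl carbon, enamine C=C towards the ketal carbon | COc1ccc2c(c1I)ccc3c2C1(Oc2cccc4cccc(c24)O1)/C=C(/N1C[C@H](F)C[C@H]1C(=O)O)\C=C/C3=O | intermediate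
19 | aldol: indane ring = C1(naph), C2(naph), C(OH), CH, spiro ketal carbon; cyclopentenone ring = CH, C=O, CH=CH, C(OH); cis-fused, (S) at the ring-fusion CH, (R) at the carbinol carbon; I at C5, OMe at C6 | COc1ccc2c(c1I)ccc3c2C1(Oc2cccc4cccc(c24)O1)[C@@H]1C(=O)C=C[C@]31O | intermediate
20 | (trimethylsilyl)acetylene | C#C[Si](C)(C)C | starting material
21 | silyl ynone: 19 with C5–I replaced by C5–C(=O)–C≡C–SiMe3; (S)-CH, (R)-C(OH) | COc1ccc2c(c1C(=O)C#C[Si](C)(C)C)ccc3c2C1(Oc2cccc4cccc(c24)O1)[C@@H]1C(=O)C=C[C@]31O | intermediate
22 | ynone: C5–C(=O)–C≡CH; (S)-CH, (R)-C(OH) | COc1ccc2c(c1C(=O)C#C)ccc3c2C1(Oc2cccc4cccc(c24)O1)[C@@H]1C(=O)C=C[C@]31O | intermediate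
23 | spiropreussione B O-methyl ether (9-methoxyphenalenone ring closed between C5 and C4); (S)-CH, (R)-C(OH) | O=C1C=Cc2cc3c(c4ccc(OC)c1c24)C1(Oc2cccc4cccc(c24)O1)[C@@H]1C(=O)C=C[C@]31O | intermediate
24 | spiropreussione B; (S)-CH, (R)-C(OH) | O=C1C=Cc2cc3c(c4ccc(O)c1c24)C1(Oc2cccc4cccc(c24)O1)[C@@H]1C(=O)C=C[C@]31O | target

**Total step count:** 17.
**Longest linear sequence:** 17 steps from 1 (compounds 9, 14 and 20 are purchased).

**Steps most likely to fail**

Step 13. The enantioface selectivity may be poor because an uncatalysed or general-base transannular closure of the reactive enedione competes with the enamine path. The enamine may also lose a ketal aryloxide by β-elimination, and the catalyst may be held back by reversible conjugate addition to the enedione. Fallback: setting out from 17, the ring is closed without chiral control by the known base-mediated aldol cyclisation of a (Z)-ene-1,4-dione (pH 8 phosphate buffer/THF, or a trace of Et3N in CH2Cl2). This should give the racemate, an equimolar mixture of 19 and its mirror image ent-19 F1. Preparative chromatography on a chiral stationary phase then separates the enantiomers, and the route is rejoined at 19.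

Step 7. The first addition may be slow because the hydrogen-bonded naphtholate is a weak nucleophile and the alkyne carbon is flanked by a peri hydrogen and an ortho ester. The second addition may revert by E1cB under base, leaving the open mono-adduct. Fallback: setting out from aldehyde 5, Roskamp homologation with ethyl diazoacetate (SnCl2 or NbCl5, CH2Cl2) gives the β-keto ester ethyl 3-[5-iodo-6-methoxy-2-(methoxycarbonyl)naphthalen-1-yl]-3-oxopropanoate F2. Acid-catalysed ketalisation of F2 with 9 under azeotropic removal of water (TsOH, toluene, Dean–Stark) gives the mixed ethyl/methyl diester ketal F3. DIBAL-H reduction of F3 as in step 8 gives the same diol, so the route is rejoined at 12.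

Step 16. Attack of the ortho methoxy oxygen on the gold-activated alkyne, followed by loss of the methyl group, may divert material to a benzochromenone. The peri carbon of the acylated naphthalene may be too weak a nucleophile, and the terminal alkyne may deactivate the catalyst as a gold acetylide. Fallback: setting out from iodide 19, carbonylative Stille coupling with tributyl(vinyl)stannane (Pd(PPh3)4, CO, toluene) gives the aryl vinyl ketone F4. Acid-promoted peri conjugate Friedel–Crafts alkylation (TfOH or Me2AlCl, CH2Cl2), the cyclisation mode of the classical phenalenone annulation of 1-acyl-2-methoxynaphthalenes, gives the 2,3-dihydrophenalenone F5. Dehydrogenation of F5 with DDQ gives the methoxyphenalenone, and the route is rejoined at 23.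

**Further compounds**
F1 | step 13 | ent-19, mirror image of the aldol; (R) at the ring-fusion CH, (S) at the carbinol carbon | COc1ccc2c(c1I)ccc3c2C1(Oc2cccc4cccc(c24)O1)[C@H]1C(=O)C=C[C@@]31O
F2 | step 7 | ethyl 3-[5-iodo-6-methoxy-2-(methoxycarbonyl)naphthalen-1-yl]-3-oxopropanoate | COc1ccc2c(C(=O)CC(=O)OCC)c(C(=O)OC)ccc2c1I
F3 | step 7 | methyl 1-[2-(2-ethoxy-2-oxoethyl)naphtho[1,8-de][1,3]dioxin-2-yl]-5-iodo-6-methoxy-2-naphthoate | COc1ccc2c(C3(CC(=O)OCC)Oc4cccc5cccc(O3)c45)c(C(=O)OC)ccc2c1I
F4 | step 16 | aryl vinyl ketone: 19 with C5–I replaced by C5–C(=O)–CH=CH2; (S)-CH, (R)-C(OH) | COc1ccc2c(c1C(=O)C=C)ccc3c2C1(Oc2cccc4cccc(c24)O1)[C@@H]1C(=O)C=C[C@]31O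
F5 | step 16 | 2,3-dihydro derivative of 23 (C5–C(=O)–CH2–CH2–C4); (S)-CH, (R)-C(OH) | O=C1CCc2cc3c(c4ccc(OC)c1c24)C1(Oc2cccc4cccc(c24)O1)[C@@H]1C(=O)C=C[C@]31O
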